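The data were computed for substances that don't exist; the scatter is artificial.

Product was the first item of the meeting: the chair noted that in the ash run it levels off well short of the charge, and the runs were laid out.

| flask | starting material | reagent | free catalyst | time |
|---|---|---|---|---|
| ash | 0.100 M | 0.100 M | 0.00200 M |  |
| oak | 0.100 M | 0.200 M | 0.00200 M |  |
| larch | 0.0500 M | 0.100 M | 0.00200 M |  |
| cedar | 0.100 M | 0.100 M | 0.00100 M |  |
| birch | 0.0600 M | 0.0600 M | 0.00200 M | 66 min |

- ash run (time / min: [product] / M): 11: 0.0152; 22: 0.0239; 33: 0.0264; 44: 0.0304; 55: 0.0305; 66: 0.0288
- oak run (time / min: [product] / M): 11: 0.0214; 22: 0.0268; 33: 0.0283; 44: 0.0323; 55: 0.0340; 66: 0.0310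
- larch run (time / min: [product] / M): 11: 0.0097; 22: 0.0188; 33: 0.0243; 44: 0.0223; 55: 0.0262; 66: 0.0297
- cedar run (time / min: [product] / M): 11: 0.0037; 22: 0.0052; 33: 0.0030; 44: 0.0032; 55: 0.0063; 66: 0.0032

(each reading ± 0.002 M)

- reaction order in [free catalyst] at the outset, round the charge of the ash run, defined at two percent of the starting material turned into product
- reaction order in [starting material] at the outset, round the charge of the ash run, defined at two percent of the starting material turned into product (one fixed amount of product, the same in the runs compared)
- product in the birch run at 66 min, as a share of the starting material charged

- Overall: starting material + reagent -> product, with free catalyst as catalyst.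
- Constant volume, constant temperature.
- The analysis sees a species whether free or bound.
- "The second partner" is reagent.
- An order is taken over about fifteen percent of the charge, up and down.

The chair took the mean of the last 3 readings of the ash, oak and cedar runs as a reading of each ceiling: 0.0299 M in ash, 0.0324 M in oak and 0.00423 M in cedar.

The first speaker argued that ash at its ceiling still held about 0.0701 M of starting material and of reagent, and that oak, with twice the reagent, stood at 1.08 of the ash ceiling. She therefore looked to the catalyst and not to either partner.

The second speaker pointed out that cedar, charged with half the free catalyst of ash, reached 0.141 of the ash ceiling. He proposed that a fixed amount z of free catalyst is lost at the start, and that the remainder makes a fixed number of turnovers N, the turnover number. Ceilings then go as C − z, where C is the free catalyst charged, and the ash and cedar ceilings give z = 8.35 × 10⁻⁴ M. He warned that this is a rough reading, since the cedar ceiling stands at 2.12 times the scatter.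

The meeting called C − z the working catalyst, A: 0.00116 M in ash and 1.65 × 10⁻⁴ M in cedar. This makes N = 25.7 for ash.

The chair then reckoned for herself. If the rate goes as A at fixed charges of both partners, the order in catalyst is the slope C/A, which is 1.72 in ash. Birch has the catalyst charge of ash, so on this reading it has the same A, and its ceiling N·A is 49.8% of its starting material. Larch, with the same catalyst charge, read 0.0297 M at 66 min, level with the ash ceiling, so she expected birch close beneath its ceiling share at 66 min.

The forecast gave 1.8 for the order in free catalyst, 0.55 for the order in starting material and 42% for birch, holding that “a small amount of catalyst, about 0.0008 M, appears to be titrated off”, with its order above the chair's slope and its birch share below her ceiling share.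

The flask gives 1.8 for the order in free catalyst, 0.74 for the order in starting material and 46.8% for birch.

    free catalyst + starting material → catalyst-substrate complex (27.66 L mol⁻¹ min⁻¹)
    catalyst-substrate complex + reagent → product + free catalyst (73.80 L mol⁻¹ min⁻¹)
    free catalyst + starting material → spent catalyst + starting material (1.032 L mol⁻¹ min⁻¹)
    free catalyst + impurity → spent catalyst

The impurity takes free catalyst at once, and the ash order stands at 1.8 because of that loss: without the impurity the same flask gives 1.0, which is C/A with A equal to C. The working catalyst also carries over to cedar, where A is 0.142 of its ash value, a figure read from ceilings. The rate of cedar over that of ash, taken early at equal product, is 0.12.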